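## Structural features

The target (numbered here O1 and C2 to C5 for ring A, C6 to C14 for the chain) is a linear furanoterpenoid with a ring system at each end. Ring A is a 4-hydroxy-3-methylfuran-2(5H)-one (a tetronic acid) joined to the chain through an exocyclic (Z)-C5=C6 double bond. Ring B is a furan that carries the chain (through C14) at its 4-position and, at its 2-position, a methylene bridge to ring C, a 3-substituted furan. Between the rings lie C7, the only stereocentre (S, methyl-bearing, directly beside the ylidene carbon C6), the C8 methylene, an (E,E)-diene C9=C10–C11=C12 with a methyl on C11, and the C13–C14 ethylene. Fragile groups are the acidic enol and the enol lactone of ring A (opened by hydroxide or alkoxide), the C7 hydrogen (allylic and vinylogously acidic, since its loss leads to an aromatic 2-oxidofuran), the two acid- and oxidant-sensitive furans with their doubly activated bridging CH2, and the diene. The real difficulty is threefold: a (Z)-ylidene tetronate must be raised beside C7 without epimerisation, the trisubstituted C11=C12 bond must be E, and ring B must be 2,4-disubstituted, a pattern that direct substitution of a 3-substituted furan does not deliver. The key step uses the fact that C2 (carbonyl), C3 (methyl), C4 (oxygen) and C5 (chain) of ring A map atom for atom onto a squaric acid derivative. Insertion of O1 between C2 and C5 of such a cyclobutenone gives ring A with a leaving group on C5, and its loss toward C6, the only neighbour with hydrogens, creates the ylidene.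

## Logic of the disconnections

28 from 27: the O–CH3 bond on the C4 oxygen is cut last. Carrying the enol as its methyl ether removes the acidic proton that would destroy the lithium, zinc and tin reagents, so every ring A intermediate is neutral. The forward step must cleave the ether by attack at the methyl carbon, without a base that could touch C7 or the lactone.

27 into 15 and 26: the C10–C11 single bond between the two alkenes is cut. This gives two halves of similar size, each with one sensitive terminus, and makes each alkene geometry the task of its own fragment. The forward coupling must join two alkenyl carbons with retention on both sides, at room temperature, without acid or base.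

15 to 14 to 13: the C10–Sn bond and then the C10–Si bond are cut, so that C9 and C10 travel as an alkyne. An alkyne has no geometry to lose and, with silicon on C10, no acidic hydrogen. The forward demands are a syn, terminal-selective hydrostannation and a desilylation that leaves the enol lactone closed.

13 to 12: the C5=C6 double bond is traced back to a C5–O acetate and a C6–H. The ylidene is then not exposed to the oxidant, and the acetate is exactly what the key step leaves on C5. The forward elimination must give the Z isomer and must not deprotonate C7.

12 to 11 (key disconnection): the O1–C2 bond is cut and C2 is rejoined to C5, contracting ring A to a four-membered ring. All of ring A, with methyl on C3 and oxygen on C4, then comes from a cyclobutenone that two carbonyl additions make from 7. The forward step must break the C5–C2 bond and not the C5–C4 bond, and must leave the silylalkyne alone.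

11 into 9 and 6 (through 10): the C5–C6 bond at the carbinol is cut. 9 has two carbonyls of different character, so the forward addition must go to the one beside the methoxy-bearing carbon. 10 must be made and used cold because it carries a silylalkyne four atoms from lithium.

9 to 7: the C3–CH3 bond is cut. The forward step is addition of a methyl nucleophile and loss of methanol.

6 to 5 to 1 and 2: the C–I bond is exchanged for C–Br, and the C8–C9 bond between sp3 and sp carbon is cut. C7 is bought with 1, and no bond to it is made or broken anywhere in the route. The forward alkynylation must displace the activated oxygen of 1 (as 3) in the presence of its primary bromide.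

26 to 24: the C11–I and C12–H bonds are removed to give an alkyne. The forward addition must be syn and must place the metal on the methyl-bearing carbon.

24 into 20 and 22 (through 23): the bond between C14 and ring B is cut. The 2,4-pattern of ring B is then bought with the ring bromide of 17 and is never in question. The forward step is an sp3–sp2 coupling that must outrun β-hydride elimination.

20 to 19 to 16 and 17 (through 18): a C–H of the bridging methylene is traced back to a carbinol C–O, and the bond between the bridging carbon and ring C is cut. The forward reduction must remove a doubly furyl-activated hydroxyl without acid damage to the rings. 22 comes from 21 by exchange of C–O for C–I.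

## Other disconnections considered

Alternative 1: The cut is the O–C2 bond of ring B, which opens the furan to the acyclic (Z)-2-(but-3-en-1-yl)-5-(furan-3-yl)pent-2-en-4-yn-1-ol A1. In the forward step KOC(CH3)3 (or AuCl3) would make the hydroxyl add 5-exo-dig to the nearer alkyne carbon. A proton shift would then aromatise the ring and turn the former alkyne terminus into the bridging CH2, giving 4-(but-3-en-1-yl)-2-(furan-3-ylmethyl)furan A2.
- In its favour: the 2,4-pattern of ring B follows from the connectivity of A1 and cannot come out wrong. No carbinol between two furans has to be reduced under acid as in step 10. The step is catalytic and a pure isomerisation.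
- Against it here: it deals only with ring B, so ring A, C7 and the ylidene still need a method of their own. A1 needs a stereodefined trisubstituted Z-alkene. The butenyl end of A2 holds neither the C11 methyl nor a handle for an E-trisubstituted alkene, so several more steps would separate A2 from a partner equivalent to 26.
- Comparison: on regiocontrol of ring B and on mildness (base or gold catalysis against stoichiometric tetravalent lead) this alternative is the better. In step count for the bis-furan half it is about equal to steps 9 to 13. As the strategic step for the whole target it is weaker, because the harder end, the ylidene tetronate beside C7, stays unsolved, whereas step 5 settles it.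

Alternative 2: The cut is the O1–C5 bond of ring A, which opens the lactone to (2E,6S,8E,10E)-13-[5-(furan-3-ylmethyl)furan-3-yl]-3-methoxy-2,6,10-trimethyltrideca-2,8,10-trien-4-ynoic acid A3. One descriptor has to be put right: lactonisation needs the carboxyl and the alkynyl group cis on the C2=C3 bond of A3, and with methoxy on C3 that arrangement is E by the sequence rule (it would be Z only without the methoxy group). In the forward step AgNO3 would activate the alkyne and the carboxyl oxygen would add anti in a 5-exo-dig closure. The product would be the methyl ether A4, which is the same compound as 27 and would be demethylated as in step 15.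
- In its favour: the step is catalytic and convergent. Ring A and the Z ylidene would arise in one stereospecific event. No stoichiometric lead and no separate elimination are needed.
- Against it here: the 6-endo-dig mode to the isomeric pyranone competes, and the donor methoxy group on C3 may shift the balance. C7 of A3 is a propargylic stereocentre next to an electron-poor enyne, exposed to allene formation under the basic conditions that would assemble A3. The tetrasubstituted C2=C3 geometry must be set beforehand. Silver would meet two furans and a diene with the whole carbon chain at stake.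
- Comparison: in stereospecificity for the ylidene this alternative is the equal of step 6, and in atom economy and metal load it is the better. In certainty of ring size the chosen plan is the better, because O1 can only be inserted into a ring whose four carbons are already joined. In step count the two are about equal, since A3 needs a coupling of its own to attach the alkyne to C3.

Alternative 3: The cuts are the C3–C4 and O–C5 bonds of ring B, which divide it into the keto sulfonium ylide dimethylsulfonium 3-(furan-3-yl)-2-oxopropan-1-ide A5 and the alkyne tert-butyldimethyl(pent-4-yn-1-yloxy)silane A6. In the forward step (Ph3P)AuNTf2 would activate A6 and the ylide carbon of A5 would attack the internal alkyne carbon. Loss of the sulfide would leave a gold carbene at the terminal carbon, and the ketone oxygen would close on it to give tert-butyl{3-[5-(furan-3-ylmethyl)furan-3-yl]propoxy}dimethylsilane A7.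
- In its favour: two simple components, one catalytic step, and a 2,4-pattern dictated by the mechanism. The silyl ether of A7 ends at C12, so an aldehyde there could be olefinated to the E-trisubstituted C11=C12 bond without any regiochemical question.
- Against it here: the methylene of A5 between ketone and ring C is doubly activated and may enolise. The free α-positions of ring C may compete as nucleophiles for the activated alkyne. A7 still needs deprotection, oxidation and olefination before it can meet the ring A half, and ring A is not addressed.
- Comparison: for ring B this alternative is the better in convergence and the equal of steps 9 to 12 in regiocontrol, and its C12 handle is better than the regioselectivity on which step 13 depends. As the strategic step for the whole molecule it is weaker than step 5, for the same reason as Alternative 1, and the step count to a partner like 26 would be about the same.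

Key step: step 5

Assumption: 1 is bought as the single (S) enantiomer (a catalogue compound of the same chiral-pool series as methyl (R)-3-hydroxy-2-methylpropanoate; its CH2Br carbon becomes C6 and its CH2OH carbon C8), and 28 is isolated as the 4-hydroxy enol tautomer.

## Route

Step 1
Reactants: 1 (S)-3-bromo-2-methylpropan-1-ol; 2 ethynyltrimethylsilane
Product: 5 (S)-(5-bromo-4-methylpent-1-yn-1-yl)trimethylsilane, via bromo triflate 3 (not isolated), via lithium silylacetylide 4 (not isolated)
Conditions: Tf2O, 2,6-lutidine, CH2Cl2, −78 °C; cold solution of 3 added to 4 (from 2, n-BuLi, excess) in THF/DMPU, −78 to −20 °C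
Reagents that add atoms: none
Why: O-Triflation followed by SN2 alkynylation of the primary triflate with a lithium acetylide; the triflate should react far faster than the primary bromide at this temperature, so the bromide is kept as the later handle. C7 is a spectator, since no bond to it is made or broken.

Step 2
Reactants: 5 (S)-(5-bromo-4-methylpent-1-yn-1-yl)trimethylsilane
Product: 6 (S)-(5-iodo-4-methylpent-1-yn-1-yl)trimethylsilane
Conditions: NaI, acetone, reflux
Reagents that add atoms: sodium iodide, [Na+].[I-]
Why: Finkelstein exchange, driven by precipitation of NaBr; the iodide is wanted because lithium–iodine exchange is fast and clean at −78 °C, and the silylalkyne is inert to iodide.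

Step 3
Reactants: 7 dimethyl squarate
Product: 9 3-methoxy-4-methylcyclobut-3-ene-1,2-dione, via lithium alkoxide adduct 8 (not isolated)
Conditions: MeLi, THF, −78 °C; (CF3CO)2O, −78 °C; then H2O
Reagents that add atoms: methyllithium, [Li]C; water, O
Why: Organolithium 1,2-addition to one vinylogous ester carbonyl, then trifluoroacetylation of the alkoxide, ionisation to a methoxy-stabilised cation and hydrolysis with loss of methanol; this is the standard one-flask entry to 3-alkoxy-4-alkylcyclobutenediones.

Step 4
Reactants: 6 (S)-(5-iodo-4-methylpent-1-yn-1-yl)trimethylsilane; 9 3-methoxy-4-methylcyclobut-3-ene-1,2-dione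
Product: 11 4-hydroxy-3-methoxy-2-methyl-4-[(2S)-2-methyl-5-(trimethylsilyl)pent-4-yn-1-yl]cyclobut-2-en-1-one (both carbinol epimers), via alkyllithium 10 (not isolated)
Conditions: 6, t-BuLi (2.1 equiv), Et2O/pentane, −78 °C; added to 9, THF, −78 °C; aq. NH4Cl
Reagents that add atoms: none
Why: Lithium–iodine exchange gives the primary alkyllithium, which is kept at −78 °C so that 4-exo-dig carbolithiation of the silylalkyne cannot start. 1,2-Addition should go to the ketone-like carbonyl next to the methoxy-bearing carbon, because the other carbonyl is deactivated as a vinylogous ester; this fixes methyl on the future C3. The carbinol centre forms without control and is removed in step 6.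

Step 5
Reactants: 11 4-hydroxy-3-methoxy-2-methyl-4-[(2S)-2-methyl-5-(trimethylsilyl)pent-4-yn-1-yl]cyclobut-2-en-1-one
Product: 12 5-acetoxy-4-methoxy-3-methyl-5-[(2S)-2-methyl-5-(trimethylsilyl)pent-4-yn-1-yl]furan-2(5H)-one (both C5 epimers)
Conditions: Pb(OAc)4, toluene, rt
Reagents that add atoms: lead tetraacetate, CC(=O)O[Pb](OC(C)=O)(OC(C)=O)OC(C)=O
Why: Ligand exchange of the tertiary hydroxyl of 11 at tetravalent lead gives an alkoxylead triacetate, and homolysis of its O–Pb bond gives the alkoxy radical on the future C5. β-Scission breaks the strained C5–C2 (carbinol–carbonyl) bond and not the C5–C4 (carbinol–alkene) bond, because the first gives a conjugated acyl radical and the second a vinyl radical; relief of four-ring strain should also make it faster than hydrogen transfer from the propargylic C8. The acyl radical is oxidised by lead to an acylium ion, and the oxygen of the ketone just formed at C5 closes on it in a 5-exo-dig attack, pre-organised by the cis C3=C4 bond, which forms O1–C2 and ring A. Acetate then caps the oxocarbenium carbon C5 to give 12, with divalent lead as the spent oxidant. The closest known reaction type is the Pb(OAc)4-mediated oxidative ring expansion of squarate-derived 4-hydroxycyclobutenones to 5-acetoxy-2(5H)-furanones. C5 of 12 is a new stereocentre with no controlling element, but both epimers (like both carbinol epimers of 11) converge in step 6, and C7 is not touched. The selectivities needed are the direction of scission (secured by the acyl-over-vinyl radical preference), methyl on C3 and methoxy on C4 (fixed by the order of additions in steps 3 and 4) and inertness of the silylalkyne (it offers no site for the oxidant).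

Step 6
Reactants: 12 5-acetoxy-4-methoxy-3-methyl-5-[(2S)-2-methyl-5-(trimethylsilyl)pent-4-yn-1-yl]furan-2(5H)-one
Product: 13 (5Z)-4-methoxy-3-methyl-5-[(2S)-2-methyl-5-(trimethylsilyl)pent-4-yn-1-ylidene]furan-2(5H)-one
Conditions: DBU, THF, 0 °C
Reagents that add atoms: none
Why: Base-mediated anti β-elimination (E2) of acetic acid across C5–C6, the only direction with hydrogens. The Z isomer should result because the chain avoids the C4 methoxy group (allylic strain) and lies on the side of O1. Short exposure at 0 °C is chosen to leave the C7 hydrogen untouched.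

Step 7
Reactants: 13 (5Z)-4-methoxy-3-methyl-5-[(2S)-2-methyl-5-(trimethylsilyl)pent-4-yn-1-ylidene]furan-2(5H)-one
Product: 14 (5Z)-4-methoxy-3-methyl-5-[(2S)-2-methylpent-4-yn-1-ylidene]furan-2(5H)-one
Conditions: Bu4NF, AcOH, THF, 0 °C
Reagents that add atoms: none
Why: Fluoride protodesilylation of an alkynylsilane; buffering with acetic acid keeps the medium non-basic, so the enol lactone stays closed and C7 is not deprotonated.

Step 8
Reactants: 14 (5Z)-4-methoxy-3-methyl-5-[(2S)-2-methylpent-4-yn-1-ylidene]furan-2(5H)-one
Product: 15 (5Z)-4-methoxy-3-methyl-5-[(2S,4E)-2-methyl-5-(tributylstannyl)pent-4-en-1-ylidene]furan-2(5H)-one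
Conditions: Bu3SnH, Pd2(dba)3 (cat.), Cy3P·HBF4 (cat.), i-Pr2NEt, CH2Cl2, 0 °C
Reagents that add atoms: tributyltin hydride, CCCC[SnH](CCCC)CCCC
Why: Palladium-catalysed syn hydrostannation of a terminal alkyne; the bulky trialkylphosphine should steer tin to the terminal carbon and give the (E)-alkenylstannane. The electron-rich ylidene is a poor acceptor for the palladium hydride.

Step 9
Reactants: 16 3-bromofuran; 17 4-bromofuran-2-carbaldehyde
Product: 19 (4-bromofuran-2-yl)(furan-3-yl)methanol (racemic), via furan-3-yllithium 18 (not isolated)
Conditions: 16, n-BuLi, Et2O, −78 °C; then 17, −78 °C; aq. NH4Cl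
Reagents that add atoms: none
Why: Bromine–lithium exchange gives the 3-lithiofuran, which keeps its position at −78 °C, and 1,2-addition to the aldehyde should be much faster than exchange with the ring bromide of 17. The carbinol centre is removed in step 10.

Step 10
Reactants: 19 (4-bromofuran-2-yl)(furan-3-yl)methanol
Product: 20 4-bromo-2-(furan-3-ylmethyl)furan
Conditions: Et3SiH (excess), CF3CO2H, CH2Cl2, −20 to 0 °C
Reagents that add atoms: none
Why: Ionic hydrogenation: acid ionises the carbinol to a cation stabilised by both furans and the silane delivers hydride. Excess silane, dilution and low temperature are meant to make reduction outrun alkylation of another furan, and the bromine lowers the nucleophilicity of ring B.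

Step 11
Reactants: 21 pent-3-yn-1-ol
Product: 22 5-iodopent-2-yne
Conditions: I2, PPh3, imidazole, CH2Cl2, 0 °C to rt
Reagents that add atoms: iodine, II
Why: Appel-type iodination of a primary alcohol through the alkoxyphosphonium iodide; the internal alkyne is inert.

Step 12
Reactants: 22 5-iodopent-2-yne; 20 4-bromo-2-(furan-3-ylmethyl)furan
Product: 24 2-(furan-3-ylmethyl)-4-(pent-3-yn-1-yl)furan, via pent-3-ynylzinc iodide 23 (not isolated)
Conditions: 22, Zn, LiCl, THF, 40 °C; then 20, Pd(OAc)2 (cat.), SPhos, THF, 50 °C
Reagents that add atoms: none
Why: Zinc insertion into the primary iodide, then Negishi sp3–sp2 coupling; the bulky biarylphosphine should promote oxidative addition into the electron-rich β-bromofuran and reductive elimination ahead of β-hydride elimination. The alkylzinc is not basic enough to touch the bridging CH2.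

Step 13
Reactants: 24 2-(furan-3-ylmethyl)-4-(pent-3-yn-1-yl)furan
Product: 26 2-(furan-3-ylmethyl)-4-[(3E)-4-iodopent-3-en-1-yl]furan, via alkenylzirconocene chloride 25 (not isolated)
Conditions: Cp2Zr(H)Cl (2.5 equiv), THF, 50 °C; then I2, −78 to 0 °C
Reagents that add atoms: iodine, II
Why: Syn hydrozirconation of the internal alkyne; with excess hydride and warming the regioisomers equilibrate toward zirconium on the less hindered, methyl-bearing carbon. Iodinolysis of the C–Zr bond with retention then gives the (E)-2-iodoalk-2-ene.

Step 14
Reactants: 15 (5Z)-4-methoxy-3-methyl-5-[(2S,4E)-2-methyl-5-(tributylstannyl)pent-4-en-1-ylidene]furan-2(5H)-one; 26 2-(furan-3-ylmethyl)-4-[(3E)-4-iodopent-3-en-1-yl]furan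
Product: 27 (5Z)-5-[(2S,4E,6E)-9-[5-(furan-3-ylmethyl)furan-3-yl]-2,6-dimethylnona-4,6-dien-1-ylidene]-4-methoxy-3-methylfuran-2(5H)-one
Conditions: Pd2(dba)3 (cat.), AsPh3, CuI, DMF, rt
Reagents that add atoms: none
Why: Stille coupling of an alkenylstannane with an alkenyl iodide, which proceeds with retention at both alkenes; the arsine ligand and CuI speed transmetalation so the α-branched iodide can couple at room temperature. The neutral medium spares the furans, the lactone and C7.

Step 15
Reactants: 27 (5Z)-5-[(2S,4E,6E)-9-[5-(furan-3-ylmethyl)furan-3-yl]-2,6-dimethylnona-4,6-dien-1-ylidene]-4-methoxy-3-methylfuran-2(5H)-one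
Product: 28 (5Z)-5-[(2S,4E,6E)-9-[5-(furan-3-ylmethyl)furan-3-yl]-2,6-dimethylnona-4,6-dien-1-ylidene]-4-hydroxy-3-methylfuran-2(5H)-one
Conditions: LiCl, DMSO, 50 °C; then cold dilute HCl
Reagents that add atoms: none
Why: SN2 O-demethylation of a vinylogous methyl ester by chloride at the methyl carbon, with the tetronate as leaving group. The reagent is not basic, so neither C7 nor the enol lactone is at risk, and brief cold acidification releases the enol.

## Compound list

1 | (S)-3-bromo-2-methylpropan-1-ol | BrC[C@@H](C)CO | starting material
2 | ethynyltrimethylsilane | C#C[Si](C)(C)C | starting material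
3 | (S)-3-bromo-2-methylpropyl trifluoromethanesulfonate | BrC[C@@H](C)COS(=O)(=O)C(F)(F)F | intermediate
4 | lithium (trimethylsilyl)acetylide | [Li]C#C[Si](C)(C)C | intermediate
5 | (S)-(5-bromo-4-methylpent-1-yn-1-yl)trimethylsilane | BrC[C@@H](C)CC#C[Si](C)(C)C | intermediate
6 | (S)-(5-iodo-4-methylpent-1-yn-1-yl)trimethylsilane | IC[C@@H](C)CC#C[Si](C)(C)C | intermediate
7 | dimethyl squarate (3,4-dimethoxycyclobut-3-ene-1,2-dione) | COC1=C(OC)C(=O)C1=O | starting material
8 | lithium 2,3-dimethoxy-1-methyl-4-oxocyclobut-2-en-1-olate | [Li+].[O-]C1(C)C(OC)=C(OC)C1=O | intermediate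
9 | 3-methoxy-4-methylcyclobut-3-ene-1,2-dione | COC1=C(C)C(=O)C1=O | intermediate
10 | [(2R)-2-methyl-5-(trimethylsilyl)pent-4-yn-1-yl]lithium (same spatial arrangement as 6; the descriptor changes by priority only) | [Li]C[C@@H](C)CC#C[Si](C)(C)C | intermediate
11 | 4-hydroxy-3-methoxy-2-methyl-4-[(2S)-2-methyl-5-(trimethylsilyl)pent-4-yn-1-yl]cyclobut-2-en-1-one (both carbinol epimers) | CC1=C(OC)C(O)(C[C@@H](C)CC#C[Si](C)(C)C)C1=O | intermediate
12 | 5-acetoxy-4-methoxy-3-methyl-5-[(2S)-2-methyl-5-(trimethylsilyl)pent-4-yn-1-yl]furan-2(5H)-one (both C5 epimers) | CC1=C(OC)C(OC(C)=O)(C[C@@H](C)CC#C[Si](C)(C)C)OC1=O | intermediate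
13 | (5Z)-4-methoxy-3-methyl-5-[(2S)-2-methyl-5-(trimethylsilyl)pent-4-yn-1-ylidene]furan-2(5H)-one | CC1=C(OC)/C(=C/[C@@H](C)CC#C[Si](C)(C)C)OC1=O | intermediate
14 | (5Z)-4-methoxy-3-methyl-5-[(2S)-2-methylpent-4-yn-1-ylidene]furan-2(5H)-one | CC1=C(OC)/C(=C/[C@@H](C)CC#C)OC1=O | intermediate
15 | (5Z)-4-methoxy-3-methyl-5-[(2S,4E)-2-methyl-5-(tributylstannyl)pent-4-en-1-ylidene]furan-2(5H)-one | CC1=C(OC)/C(=C/[C@@H](C)C/C=C/[Sn](CCCC)(CCCC)CCCC)OC1=O | intermediate
16 | 3-bromofuran | Brc1ccoc1 | starting material
17 | 4-bromofuran-2-carbaldehyde | O=Cc1cc(Br)co1 | starting material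
18 | furan-3-yllithium | [Li]c1ccoc1 | intermediate
19 | (4-bromofuran-2-yl)(furan-3-yl)methanol (racemic) | OC(c1ccoc1)c1cc(Br)co1 | intermediate
20 | 4-bromo-2-(furan-3-ylmethyl)furan | Brc1coc(Cc2ccoc2)c1 | intermediate
21 | pent-3-yn-1-ol | CC#CCCO | starting material
22 | 5-iodopent-2-yne | CC#CCCI | intermediate
23 | (pent-3-yn-1-yl)zinc iodide | CC#CCC[Zn]I | intermediate
24 | 2-(furan-3-ylmethyl)-4-(pent-3-yn-1-yl)furan | CC#CCCc1coc(Cc2ccoc2)c1 | intermediate
25 | chlorobis(cyclopentadienyl){(2E)-5-[5-(furan-3-ylmethyl)furan-3-yl]pent-2-en-2-yl}zirconium | Cl[Zr](C1C=CC=C1)(C1C=CC=C1)/C(C)=C/CCc1coc(Cc2ccoc2)c1 | intermediate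
26 | 2-(furan-3-ylmethyl)-4-[(3E)-4-iodopent-3-en-1-yl]furan | I/C(C)=C/CCc1coc(Cc2ccoc2)c1 | intermediate
27 | (5Z)-5-[(2S,4E,6E)-9-[5-(furan-3-ylmethyl)furan-3-yl]-2,6-dimethylnona-4,6-dien-1-ylidene]-4-methoxy-3-methylfuran-2(5H)-one | CC1=C(OC)/C(=C/[C@@H](C)C/C=C/C(C)=C/CCc2coc(Cc3ccoc3)c2)OC1=O | intermediate
28 | (5Z)-5-[(2S,4E,6E)-9-[5-(furan-3-ylmethyl)furan-3-yl]-2,6-dimethylnona-4,6-dien-1-ylidene]-4-hydroxy-3-methylfuran-2(5H)-one | CC1=C(O)/C(=C/[C@@H](C)C/C=C/C(C)=C/CCc2coc(Cc3ccoc3)c2)OC1=O | target

## Step count and least certain steps

Total: 15 steps. Longest linear sequence: 9 steps (1, 2, 4, 5, 6, 7, 8, 14, 15) from 1. The bis-furan branch (steps 9, 10, 12, 13) and the squarate branch (step 3) are shorter.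

Step 5 (key step). What may go wrong: hydrogen transfer from the propargylic C8 to the alkoxy radical may compete with ring scission. Ionisation and hydrolysis of the C5 acetate of 12 during work-up could also drain material into a ring-opened keto acid. Fallback: ring A is built by the aldol route to ylidene tetronates, which needs no cyclobutenone. It sets out from 6, which is oxidised with trimethylamine N-oxide in DMSO to (S)-2-methyl-5-(trimethylsilyl)pent-4-ynal F1. 4-Methoxy-3-methylfuran-2(5H)-one F2 (from 3-methyltetronic acid and dimethyl sulfate) is deprotonated at C5 with LiN(i-Pr)2 in THF at −78 °C and added to F1. This gives 5-[(2S)-1-hydroxy-2-methyl-5-(trimethylsilyl)pent-4-yn-1-yl]-4-methoxy-3-methylfuran-2(5H)-one F3. Mesylation (MsCl, Et3N) gives (2S)-1-(3-methoxy-4-methyl-5-oxo-2,5-dihydrofuran-2-yl)-2-methyl-5-(trimethylsilyl)pent-4-yn-1-yl methanesulfonate F4, and DBU eliminates it to the Z ylidene, so the fallback comes back to the route at 13. Its price is an α-branched aldehyde that can epimerise, which is why it is the second choice.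

Step 10. What may go wrong: the cation between the two furans may alkylate a free α-position of another furan faster than the silane reduces it, leading to oligomers, or the acid may open a furan ring. Fallback: the bridging methylene is made without acid or cation. It sets out from 17, which is condensed with 4-methylbenzenesulfonohydrazide in methanol to N'-[(E)-(4-bromofuran-2-yl)methylidene]-4-methylbenzenesulfonohydrazide F5. Heating F5 with commercial furan-3-ylboronic acid and K2CO3 in dioxane (metal-free reductive coupling through the diazoalkane and a boron intermediate that is protonated off) should give the diarylmethane directly and comes back to the route at 20.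

Step 13. What may go wrong: incomplete regiocontrol of the hydrozirconation would put part of the zirconium on C12 and give an isomeric 3-iodoalkene that is hard to separate and would be carried into 27. Excess iodine could also iodinate a furan. Fallback: the C11=C12 bond is made from an aldehyde carbon, so that its regiochemistry is fixed by construction.
- It sets out from 20: Negishi coupling with commercial (3-ethoxy-3-oxopropyl)zinc bromide gives ethyl 3-[5-(furan-3-ylmethyl)furan-3-yl]propanoate F6.
- i-Bu2AlH at −78 °C gives 3-[5-(furan-3-ylmethyl)furan-3-yl]propanal F7.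
- Corey–Fuchs olefination (CBr4, PPh3) gives 4-(4,4-dibromobut-3-en-1-yl)-2-(furan-3-ylmethyl)furan F8.
- Stille coupling of F8 with 15 (Pd2(dba)3, tri(2-furyl)phosphine, toluene), selective for the bromide trans to the chain, gives (5Z)-5-[(2S,4E,6Z)-6-bromo-9-[5-(furan-3-ylmethyl)furan-3-yl]-2-methylnona-4,6-dien-1-ylidene]-4-methoxy-3-methylfuran-2(5H)-one F9.
- Negishi methylation of F9 (MeZnCl, Pd(P(t-Bu)3)2, THF) with retention comes back to the route at 27.

Step 8. What may go wrong: tin may be delivered in part to the internal alkyne carbon, and palladium hydride may reduce or isomerise the ylidene. Fallback: the alkenyl metal is changed from tin to boron. It sets out from 14: hydroboration with pinacolborane catalysed by Cp2Zr(H)Cl gives (5Z)-4-methoxy-3-methyl-5-[(2S,4E)-2-methyl-5-(4,4,5,5-tetramethyl-1,3,2-dioxaborolan-2-yl)pent-4-en-1-ylidene]furan-2(5H)-one F10. Suzuki–Miyaura coupling of F10 with 26 (PdCl2(dppf), K3PO4, DMF/H2O, rt) comes back to the route at 27.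

Step 15. What may go wrong: demethylation of the fully assembled molecule may be slow at a temperature the diene and furans tolerate, and prolonged heating may cause Z/E isomerisation of the ylidene or decomposition. Fallback: the methyl ether is exchanged early for a fluoride-labile ether.
- It sets out from 14, a small and robust compound that can be heated with LiCl in DMSO as long as needed, giving (5Z)-4-hydroxy-3-methyl-5-[(2S)-2-methylpent-4-yn-1-ylidene]furan-2(5H)-one F11.
- Mitsunobu etherification with 2-(trimethylsilyl)ethanol (PPh3, diisopropyl azodicarboxylate) gives (5Z)-3-methyl-5-[(2S)-2-methylpent-4-yn-1-ylidene]-4-[2-(trimethylsilyl)ethoxy]furan-2(5H)-one F12.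
- Hydrostannation as in step 8 gives (5Z)-3-methyl-5-[(2S,4E)-2-methyl-5-(tributylstannyl)pent-4-en-1-ylidene]-4-[2-(trimethylsilyl)ethoxy]furan-2(5H)-one F13.
- Stille coupling with 26 as in step 14 gives (5Z)-5-[(2S,4E,6E)-9-[5-(furan-3-ylmethyl)furan-3-yl]-2,6-dimethylnona-4,6-dien-1-ylidene]-3-methyl-4-[2-(trimethylsilyl)ethoxy]furan-2(5H)-one F14.
- Bu4NF in THF at 0 °C, then mild acidification, comes back to the route at 28.

## Further compounds

F1 | step 5 | (S)-2-methyl-5-(trimethylsilyl)pent-4-ynal | O=C[C@@H](C)CC#C[Si](C)(C)C
F2 | step 5 | 4-methoxy-3-methylfuran-2(5H)-one | CC1=C(OC)COC1=O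
F3 | step 5 | 5-[(2S)-1-hydroxy-2-methyl-5-(trimethylsilyl)pent-4-yn-1-yl]-4-methoxy-3-methylfuran-2(5H)-one (mixture at C5 and carbinol) | CC1=C(OC)C(C(O)[C@@H](C)CC#C[Si](C)(C)C)OC1=O
F4 | step 5 | (2S)-1-(3-methoxy-4-methyl-5-oxo-2,5-dihydrofuran-2-yl)-2-methyl-5-(trimethylsilyl)pent-4-yn-1-yl methanesulfonate | CC1=C(OC)C(C(OS(C)(=O)=O)[C@@H](C)CC#C[Si](C)(C)C)OC1=O
F5 | step 10 | N'-[(E)-(4-bromofuran-2-yl)methylidene]-4-methylbenzenesulfonohydrazide | Cc1ccc(cc1)S(=O)(=O)N/N=C/c1cc(Br)co1
F6 | step 13 | ethyl 3-[5-(furan-3-ylmethyl)furan-3-yl]propanoate | CCOC(=O)CCc1coc(Cc2ccoc2)c1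
F7 | step 13 | 3-[5-(furan-3-ylmethyl)furan-3-yl]propanal | O=CCCc1coc(Cc2ccoc2)c1
F8 | step 13 | 4-(4,4-dibromobut-3-en-1-yl)-2-(furan-3-ylmethyl)furan | BrC(Br)=CCCc1coc(Cc2ccoc2)c1
F9 | step 13 | (5Z)-5-[(2S,4E,6Z)-6-bromo-9-[5-(furan-3-ylmethyl)furan-3-yl]-2-methylnona-4,6-dien-1-ylidene]-4-methoxy-3-methylfuran-2(5H)-one | CC1=C(OC)/C(=C/[C@@H](C)C/C=C/C(Br)=C/CCc2coc(Cc3ccoc3)c2)OC1=O
F10 | step 8 | (5Z)-4-methoxy-3-methyl-5-[(2S,4E)-2-methyl-5-(4,4,5,5-tetramethyl-1,3,2-dioxaborolan-2-yl)pent-4-en-1-ylidene]furan-2(5H)-one | CC1=C(OC)/C(=C/[C@@H](C)C/C=C/B2OC(C)(C)C(C)(C)O2)OC1=O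
F11 | step 15 | (5Z)-4-hydroxy-3-methyl-5-[(2S)-2-methylpent-4-yn-1-ylidene]furan-2(5H)-one | CC1=C(O)/C(=C/[C@@H](C)CC#C)OC1=O
F12 | step 15 | (5Z)-3-methyl-5-[(2S)-2-methylpent-4-yn-1-ylidene]-4-[2-(trimethylsilyl)ethoxy]furan-2(5H)-one | CC1=C(OCC[Si](C)(C)C)/C(=C/[C@@H](C)CC#C)OC1=O
F13 | step 15 | (5Z)-3-methyl-5-[(2S,4E)-2-methyl-5-(tributylstannyl)pent-4-en-1-ylidene]-4-[2-(trimethylsilyl)ethoxy]furan-2(5H)-one | CC1=C(OCC[Si](C)(C)C)/C(=C/[C@@H](C)C/C=C/[Sn](CCCC)(CCCC)CCCC)OC1=O
F14 | step 15 | (5Z)-5-[(2S,4E,6E)-9-[5-(furan-3-ylmethyl)furan-3-yl]-2,6-dimethylnona-4,6-dien-1-ylidene]-3-methyl-4-[2-(trimethylsilyl)ethoxy]furan-2(5H)-one | CC1=C(OCC[Si](C)(C)C)/C(=C/[C@@H](C)C/C=C/C(C)=C/CCc2coc(Cc3ccoc3)c2)OC1=O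
A1 | alternative 1 | (Z)-2-(but-3-en-1-yl)-5-(furan-3-yl)pent-2-en-4-yn-1-ol | OC/C(CCC=C)=C\C#Cc1ccoc1
A2 | alternative 1 | 4-(but-3-en-1-yl)-2-(furan-3-ylmethyl)furan | C=CCCc1coc(Cc2ccoc2)c1
A3 | alternative 2 | (2E,6S,8E,10E)-13-[5-(furan-3-ylmethyl)furan-3-yl]-3-methoxy-2,6,10-trimethyltrideca-2,8,10-trien-4-ynoic acid | C/C(C(=O)O)=C(\OC)C#C[C@@H](C)C/C=C/C(C)=C/CCc1coc(Cc2ccoc2)c1
A4 | alternative 2 | (5Z)-5-[(2S,4E,6E)-9-[5-(furan-3-ylmethyl)furan-3-yl]-2,6-dimethylnona-4,6-dien-1-ylidene]-4-methoxy-3-methylfuran-2(5H)-one | CC1=C(OC)/C(=C/[C@@H](C)C/C=C/C(C)=C/CCc2coc(Cc3ccoc3)c2)OC1=O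
A5 | alternative 3 | dimethylsulfonium 3-(furan-3-yl)-2-oxopropan-1-ide | C[S+](C)[CH-]C(=O)Cc1ccoc1
A6 | alternative 3 | tert-butyldimethyl(pent-4-yn-1-yloxy)silane | C#CCCCO[Si](C)(C)C(C)(C)C
A7 | alternative 3 | tert-butyl{3-[5-(furan-3-ylmethyl)furan-3-yl]propoxy}dimethylsilane | CC(C)(C)[Si](C)(C)OCCCc1coc(Cc2ccoc2)c1
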